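**Plan**

- Retrosynthesis: the stilbene C=C is cut first (Horner–Wadsworth–Emmons), giving a 6-formyl-2,3-dihydro-1,4-benzodioxine and a resorcinol benzylphosphonate. The dioxane ring is then cut at the aryl ether bond O1–C8a and at the benzylic bond C3–O4, giving 4-fluoro-3-hydroxybenzaldehyde and a cis-3-arylglycidyl trityl ether.
- Enabling feature: C8a, the arene carbon bonded to O1, is para to C6, the carbon that carries the stilbene. With C6 held as CHO, a C8a–F bond becomes an SNAr site, and the CHO afterwards becomes the alkene carbon.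
- Forward order: syringaldehyde → (Z)-cinnamate → cis-glycidate → cis-epoxy trityl ether. One operation then forms C3–O4 (phenoxide opens the epoxide) and closes the dioxane ring through O1–C8a (the released alkoxide displaces fluoride). Olefination and global acid deprotection finish the route.
- Stereochemistry: the Jacobsen epoxidation sets both centres (catalyst control). Inversion at the benzylic carbon and retention at the carbinol carbon turn the cis-epoxide into the trans-(2R,3R) ring. The (E)-alkene comes from the phosphonate olefination.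

Key step: step 6

Assumption (remark on the chemistry): the (S,S)-enantiomer of Mn(salen)Cl is taken to deliver the (2S,3S)-cis-glycidate, by analogy with simple (Z)-cinnamate esters; should the sense be opposite, the (R,R)-catalyst would be used. Here salen is the dianion of N,N'-bis(3,5-di-tert-butylsalicylidene)-trans-1,2-cyclohexanediamine.

**Step 1**
Reactants: 1 syringaldehyde (4-hydroxy-3,5-dimethoxybenzaldehyde)
Product: 2 4-(methoxymethoxy)-3,5-dimethoxybenzaldehyde
Conditions: MOMCl, iPr2NEt, CH2Cl2, 0 °C to rt
Reagents that add atoms: chloromethyl methyl ether (MOMCl), COCCl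
Why: Williamson-type O-alkylation of the phenol by the α-chloro ether should give the MOM acetal, which blocks quinone-methide chemistry in the later basic steps and is removable by acid.

**Step 2**
Reactants: 2 4-(methoxymethoxy)-3,5-dimethoxybenzaldehyde
Product: 3 methyl (2Z)-3-[4-(methoxymethoxy)-3,5-dimethoxyphenyl]prop-2-enoate
Conditions: (CF3CH2O)2P(O)CH2CO2Me, KN(SiMe3)2, 18-crown-6, THF, −78 °C
Reagents that add atoms: methyl bis(2,2,2-trifluoroethyl)phosphonoacetate, COC(=O)CP(=O)(OCC(F)(F)F)OCC(F)(F)F
Why: In the Still–Gennari olefination the electron-poor phosphonate eliminates fast from the kinetic adduct under dissociating conditions, which should give the (Z)-enoate from an aromatic aldehyde.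

**Step 3**
Reactants: 3 methyl (2Z)-3-[4-(methoxymethoxy)-3,5-dimethoxyphenyl]prop-2-enoate
Product: 4 methyl (2S,3S)-3-[4-(methoxymethoxy)-3,5-dimethoxyphenyl]oxirane-2-carboxylate (cis-glycidate)
Conditions: (S,S)-Mn(salen)Cl (cat.), NaOCl (aq, buffered to pH 11), 4-phenylpyridine N-oxide, CH2Cl2, 0 °C
Reagents that add atoms: sodium hypochlorite, [Na+].[O-]Cl
Why: In the Jacobsen epoxidation, for which aryl-conjugated cis-alkenes such as (Z)-cinnamates are the best substrate class, the chiral salen ligand directs oxygen transfer to one face of the alkene and so should set C2 and C3 together as (2S,3S), the N-oxide additive limiting leakage to the trans-epoxide.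

**Step 4**
Reactants: 4 methyl (2S,3S)-3-[4-(methoxymethoxy)-3,5-dimethoxyphenyl]oxirane-2-carboxylate
Product: 5 [(2R,3S)-3-[4-(methoxymethoxy)-3,5-dimethoxyphenyl]oxiran-2-yl]methanol (cis)
Conditions: NaBH4, MeOH/THF, 0 °C
Reagents that add atoms: none
Why: Borohydride reduction of the α-oxygen-activated ester should give the primary alcohol without opening the epoxide or touching either stereocentre (the descriptor at C2 changes only by priority).

**Step 5**
Reactants: 5 [(2R,3S)-3-[4-(methoxymethoxy)-3,5-dimethoxyphenyl]oxiran-2-yl]methanol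
Product: 6 (2R,3S)-3-[4-(methoxymethoxy)-3,5-dimethoxyphenyl]-2-[(triphenylmethoxy)methyl]oxirane
Conditions: TrCl, Et3N, DMAP (cat.), CH2Cl2, rt
Reagents that add atoms: trityl chloride (chlorotriphenylmethane), ClC(c1ccccc1)(c1ccccc1)c1ccccc1
Why: Tritylation of the primary alcohol should give a base-stable, non-migrating ether that rules out Payne rearrangement and a primary alkoxide in the next step and falls off under the final acid treatment.

**Step 6**
Reactants: 6 (2R,3S)-3-[4-(methoxymethoxy)-3,5-dimethoxyphenyl]-2-[(triphenylmethoxy)methyl]oxirane; 7 4-fluoro-3-hydroxybenzaldehyde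
Product: 9 (2R,3R)-3-[4-(methoxymethoxy)-3,5-dimethoxyphenyl]-2-[(triphenylmethoxy)methyl]-2,3-dihydro-1,4-benzodioxine-6-carbaldehyde, via ring-opened fluoroaryl ether alcohol 8 (not isolated)
Conditions: Cs2CO3, DMF, 90 °C (7 in slight excess)
Reagents that add atoms: none
Why: Cs2CO3 converts 7 into its phenoxide, which opens the cis-epoxide of 6 by SN2 attack at the benzylic carbon, so that the alkoxide of 8 is formed directly beside the aryl fluoride; this alkoxide adds to the fluorine-bearing carbon para to the formyl group (Meisenheimer adduct stabilised by the para-CHO) and fluoride leaves, which forms the O1–C8a bond and closes the 1,4-dioxane ring. The closest known reaction types are the benzylic opening of 3-arylglycidol derivatives by phenoxides and the tandem epoxide-opening/aryl C–O cyclisation of 2-halophenols to 2,3-dihydro-1,4-benzodioxines, run here without metal because the formyl group activates the ring. The dioxane ring closes by a 6-exo-trig addition–elimination at C8a. C3 is set by inversion of the (3S) epoxide carbon (substrate control), and C2 keeps the configuration from step 3 because its C–O bond is never broken, so the cis-epoxide should map onto the trans-(2R,3R) ring. The step needs opening at the benzylic carbon and closure only through the secondary alkoxide: the first should be secured by benzylic activation and by the bulky, inductively deactivating CH2OTr arm on the other epoxide carbon, the second by the trityl cap (no primary alkoxide, no seven-membered closure) and by the fact that only the C–F bond para to CHO is activated, the phenoxide of 7 itself being too electron-rich to self-condense.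

**Step 7**
Reactants: 10 3,5-dihydroxybenzyl alcohol
Product: 11 [3,5-bis(methoxymethoxy)phenyl]methanol
Conditions: NaH (2.1 equiv), DMF, 0 °C; then MOMCl (2.1 equiv)
Reagents that add atoms: chloromethyl methyl ether (MOMCl), COCCl
Why: NaH should deprotonate only the two phenols, which are far more acidic than the benzylic alcohol, and the phenoxides are then alkylated selectively (Williamson-type acetal protection).

**Step 8**
Reactants: 11 [3,5-bis(methoxymethoxy)phenyl]methanol
Product: 12 1-(bromomethyl)-3,5-bis(methoxymethoxy)benzene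
Conditions: CBr4, PPh3, CH2Cl2, 0 °C
Reagents that add atoms: carbon tetrabromide, BrC(Br)(Br)Br
Why: The Appel reaction should convert the benzylic alcohol into the bromide under essentially neutral conditions that leave the aryl MOM ethers intact.

**Step 9**
Reactants: 12 1-(bromomethyl)-3,5-bis(methoxymethoxy)benzene
Product: 13 diethyl {[3,5-bis(methoxymethoxy)phenyl]methyl}phosphonate
Conditions: P(OEt)3 (neat), 130 °C
Reagents that add atoms: triethyl phosphite, CCOP(OCC)OCC
Why: In the Michaelis–Arbuzov reaction the phosphite should displace the benzylic bromide and the phosphonium intermediate lose bromoethane to give the phosphonate.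

**Step 10**
Reactants: 9 (2R,3R)-3-[4-(methoxymethoxy)-3,5-dimethoxyphenyl]-2-[(triphenylmethoxy)methyl]-2,3-dihydro-1,4-benzodioxine-6-carbaldehyde; 13 diethyl {[3,5-bis(methoxymethoxy)phenyl]methyl}phosphonate
Product: 14 (2R,3R)-6-{(E)-2-[3,5-bis(methoxymethoxy)phenyl]ethenyl}-3-[4-(methoxymethoxy)-3,5-dimethoxyphenyl]-2-[(triphenylmethoxy)methyl]-2,3-dihydro-1,4-benzodioxine
Conditions: KOtBu, THF, 0 °C to rt
Reagents that add atoms: none
Why: In the Horner–Wadsworth–Emmons olefination the benzylic phosphonate anion adds reversibly to the non-enolisable aldehyde and should eliminate to the thermodynamically preferred (E)-stilbene, the ring stereocentres having no acidifying neighbour and therefore being untouched by the base.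

**Step 11**
Reactants: 14 (2R,3R)-6-{(E)-2-[3,5-bis(methoxymethoxy)phenyl]ethenyl}-3-[4-(methoxymethoxy)-3,5-dimethoxyphenyl]-2-[(triphenylmethoxy)methyl]-2,3-dihydro-1,4-benzodioxine
Product: 15 target
Conditions: HCl (1.25 M in MeOH), MeOH/CH2Cl2, 0 °C to rt
Reagents that add atoms: none
Why: Acid-catalysed acetal exchange of the three aryl MOM ethers and SN1 methanolysis of the trityl ether, both cations being trapped by methanol, should release all four hydroxyl groups in one operation, with the benzodioxane ring and its two centres expected to tolerate dilute acid at room temperature.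

**Compound list**

1 | syringaldehyde (4-hydroxy-3,5-dimethoxybenzaldehyde) | COc1cc(C=O)cc(OC)c1O | starting material
2 | 4-(methoxymethoxy)-3,5-dimethoxybenzaldehyde | COCOc1c(OC)cc(C=O)cc1OC | intermediate
3 | methyl (2Z)-3-[4-(methoxymethoxy)-3,5-dimethoxyphenyl]prop-2-enoate | COCOc1c(OC)cc(/C=C\C(=O)OC)cc1OC | intermediate
4 | methyl (2S,3S)-3-[4-(methoxymethoxy)-3,5-dimethoxyphenyl]oxirane-2-carboxylate (cis) | COCOc1c(OC)cc([C@@H]2O[C@@H]2C(=O)OC)cc1OC | intermediate
5 | [(2R,3S)-3-[4-(methoxymethoxy)-3,5-dimethoxyphenyl]oxiran-2-yl]methanol (cis) | COCOc1c(OC)cc([C@@H]2O[C@@H]2CO)cc1OC | intermediate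
6 | (2R,3S)-3-[4-(methoxymethoxy)-3,5-dimethoxyphenyl]-2-[(triphenylmethoxy)methyl]oxirane (cis) | COCOc1c(OC)cc([C@@H]2O[C@@H]2COC(c3ccccc3)(c3ccccc3)c3ccccc3)cc1OC | intermediate
7 | 4-fluoro-3-hydroxybenzaldehyde | O=Cc1ccc(F)c(O)c1 | starting material
8 | 4-fluoro-3-{[(1R,2R)-2-hydroxy-1-[4-(methoxymethoxy)-3,5-dimethoxyphenyl]-3-(triphenylmethoxy)propyl]oxy}benzaldehyde (formed as its cesium alkoxide, not isolated) | COCOc1c(OC)cc([C@@H](Oc2cc(C=O)ccc2F)[C@H](O)COC(c3ccccc3)(c3ccccc3)c3ccccc3)cc1OC | intermediate
9 | (2R,3R)-3-[4-(methoxymethoxy)-3,5-dimethoxyphenyl]-2-[(triphenylmethoxy)methyl]-2,3-dihydro-1,4-benzodioxine-6-carbaldehyde | COCOc1c(OC)cc([C@H]2Oc3cc(C=O)ccc3O[C@@H]2COC(c4ccccc4)(c4ccccc4)c4ccccc4)cc1OC | intermediate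
10 | 3,5-dihydroxybenzyl alcohol | OCc1cc(O)cc(O)c1 | starting material
11 | [3,5-bis(methoxymethoxy)phenyl]methanol | COCOc1cc(CO)cc(OCOC)c1 | intermediate
12 | 1-(bromomethyl)-3,5-bis(methoxymethoxy)benzene | COCOc1cc(CBr)cc(OCOC)c1 | intermediate
13 | diethyl {[3,5-bis(methoxymethoxy)phenyl]methyl}phosphonate | CCOP(=O)(Cc1cc(OCOC)cc(OCOC)c1)OCC | intermediate
14 | (2R,3R)-6-{(E)-2-[3,5-bis(methoxymethoxy)phenyl]ethenyl}-3-[4-(methoxymethoxy)-3,5-dimethoxyphenyl]-2-[(triphenylmethoxy)methyl]-2,3-dihydro-1,4-benzodioxine | COCOc1c(OC)cc([C@H]2Oc3cc(/C=C/c4cc(OCOC)cc(OCOC)c4)ccc3O[C@@H]2COC(c5ccccc5)(c5ccccc5)c5ccccc5)cc1OC | intermediate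
15 | 5-{(E)-2-[(2R,3R)-3-(4-hydroxy-3,5-dimethoxyphenyl)-2-(hydroxymethyl)-2,3-dihydro-1,4-benzodioxin-6-yl]ethenyl}benzene-1,3-diol | COc1cc([C@H]2Oc3cc(/C=C/c4cc(O)cc(O)c4)ccc3O[C@@H]2CO)cc(OC)c1O | target

**Totals**

Total step count: 11. Longest linear sequence: 8 steps (steps 1–6, 10 and 11, from syringaldehyde); steps 7–9 make the phosphonate in a side branch.

**Steps most likely to fail**

Step 6. What may go wrong: the electron-poor phenoxide may open the hindered cis-epoxide too slowly, or at the non-benzylic carbon, in the aprotic medium, so that intermolecular aryl ether formation or side reactions of the aldehyde outrun the ring closure. The fallback separates the two events and closes the ring by metal catalysis instead of SNAr. It sets out from 5: opening of the free epoxy alcohol with 4-bromo-3-hydroxybenzaldehyde (NaOH, 1.1 equiv, H2O/dioxane, 70 °C), where the free hydroxyl and the protic medium favour attack at the benzylic carbon, should give 4-bromo-3-{[(1R,2R)-2,3-dihydroxy-1-[4-(methoxymethoxy)-3,5-dimethoxyphenyl]propyl]oxy}benzaldehyde F1. Selective tritylation of the primary hydroxyl (TrCl, Et3N, DMAP, CH2Cl2) should give 4-bromo-3-{[(1R,2R)-2-hydroxy-1-[4-(methoxymethoxy)-3,5-dimethoxyphenyl]-3-(triphenylmethoxy)propyl]oxy}benzaldehyde F2. Intramolecular palladium-catalysed C–O coupling (Pd(OAc)2, 2-(di-tert-butylphosphino)-1,1'-binaphthyl, Cs2CO3, toluene, 80 °C) should then form the same O1–C8a bond with retention at the carbinol carbon and come back to the route at 9.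

Step 3. What may go wrong: partial loss of the cis geometry through stepwise oxygen transfer to the electron-rich aryl alkene, incomplete facial selectivity, or oxidative attack on the trialkoxyarene. The fallback replaces catalyst-controlled epoxidation of the ester by hydroxyl-directed epoxidation of the allylic alcohol. It sets out from 3: reduction with iBu2AlH (CH2Cl2, −78 °C) should give (2Z)-3-[4-(methoxymethoxy)-3,5-dimethoxyphenyl]prop-2-en-1-ol F3. Sharpless asymmetric epoxidation of it (Ti(OiPr)4, D-(−)-diethyl tartrate, tBuOOH, 4 Å molecular sieves, CH2Cl2, −20 °C) is a concerted oxygen transfer that cannot scramble the alkene geometry; it should give the cis-epoxy alcohol directly and come back to the route at 5, replacing steps 3 and 4.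

Step 11. What may go wrong: the methoxymethyl and trityl cations released by acid may be captured by the electron-rich resorcinol ring, the stilbene may add methanol or oligomerise, and long exposure may reversibly ionise the benzylic C3–O4 bond. The fallback removes the protecting groups before the resorcinol ring exists and builds the stilbene last from unprotected partners. It sets out from 9: the same acid treatment at the aldehyde stage should give (2R,3R)-3-(4-hydroxy-3,5-dimethoxyphenyl)-2-(hydroxymethyl)-2,3-dihydro-1,4-benzodioxine-6-carbaldehyde F4. Wittig methylenation with excess ylide (Ph3PCH3Br, KOtBu, THF) should give [(2R,3R)-6-ethenyl-3-(4-hydroxy-3,5-dimethoxyphenyl)-2,3-dihydro-1,4-benzodioxin-2-yl]methanol F5. Mizoroki–Heck coupling of it with 5-iodobenzene-1,3-diol (Pd(OAc)2, P(o-tol)3, Et3N, DMF, 90 °C) should give the (E)-stilbene and arrive at 15, replacing steps 7–11.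

**Further compounds**

F1 | step 6 | 4-bromo-3-{[(1R,2R)-2,3-dihydroxy-1-[4-(methoxymethoxy)-3,5-dimethoxyphenyl]propyl]oxy}benzaldehyde | COCOc1c(OC)cc([C@@H](Oc2cc(C=O)ccc2Br)[C@H](O)CO)cc1OC
F2 | step 6 | 4-bromo-3-{[(1R,2R)-2-hydroxy-1-[4-(methoxymethoxy)-3,5-dimethoxyphenyl]-3-(triphenylmethoxy)propyl]oxy}benzaldehyde | COCOc1c(OC)cc([C@@H](Oc2cc(C=O)ccc2Br)[C@H](O)COC(c3ccccc3)(c3ccccc3)c3ccccc3)cc1OC
F3 | step 3 | (2Z)-3-[4-(methoxymethoxy)-3,5-dimethoxyphenyl]prop-2-en-1-ol | COCOc1c(OC)cc(/C=C\CO)cc1OC
F4 | step 11 | (2R,3R)-3-(4-hydroxy-3,5-dimethoxyphenyl)-2-(hydroxymethyl)-2,3-dihydro-1,4-benzodioxine-6-carbaldehyde | COc1cc([C@H]2Oc3cc(C=O)ccc3O[C@@H]2CO)cc(OC)c1O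
F5 | step 11 | [(2R,3R)-6-ethenyl-3-(4-hydroxy-3,5-dimethoxyphenyl)-2,3-dihydro-1,4-benzodioxin-2-yl]methanol | COc1cc([C@H]2Oc3cc(C=C)ccc3O[C@@H]2CO)cc(OC)c1O
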